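**Retrosynthetic overview**
1. Target 16 ⇒ alkyne 10 + benzylic bromide 13: syn-methylalumination of the alkyne and Pd coupling form the side-chain C3–CH3 and C1–C2 bonds and fix the 2E alkene.
2. 10 ⇒ allylic alcohol 6 + allenylboronate 7: one-flask oxidation and chiral phosphoric acid catalysed allenylboration form the C4–C5 bond and the only stereocentre (5S); this is the proposed new step.
3. 6 ⇒ allylic bromide 3 + 3-methylfuran 4 (SN2 at C8); 3 ⇐ geranyl acetate 1 (SeO2 allylic oxidation, Appel), which supplies the 6E and 10E alkenes.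
4. 13 ⇐ 2,6-dimethylhydroquinone 11 (acetylation, benzylic bromination).
5. No ring is built: the furan ring (from 4) is attached first and the benzene ring (from 11) last.

Assumption: (S)-TRIP [(S)-3,3'-bis(2,4,6-triisopropylphenyl)-1,1'-binaphthyl-2,2'-diyl hydrogen phosphate] is taken to direct attack to the Si face of the enal, the mirror of the Re-face attack known for the (R) acid; the sign is checked on 10 by Mosher ester analysis and the (R) acid is used if it is opposite.

**Route**

Step 1
Reactants: 1 geranyl acetate [(2E)-3,7-dimethylocta-2,6-dien-1-yl acetate]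
Product: 2 (2E,6E)-8-hydroxy-3,7-dimethylocta-2,6-dien-1-yl acetate
Conditions: SeO2 (0.1 equiv), t-BuOOH (3 equiv), salicylic acid (0.1 equiv), CH2Cl2, rt
Reagents that add atoms: tert-butyl hydroperoxide CC(C)(C)OO
Why: Sharpless SeO2/t-BuOOH allylic oxidation (ene reaction, then [2,3]-sigmatropic shift) hydroxylates only the E-methyl group of the electron-rich terminal alkene, because the C2 alkene is deactivated by the allylic acetate.

Step 2
Reactants: 2 (2E,6E)-8-hydroxy-3,7-dimethylocta-2,6-dien-1-yl acetate
Product: 3 (2E,6E)-8-bromo-3,7-dimethylocta-2,6-dien-1-yl acetate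
Conditions: CBr4, PPh3, CH2Cl2, 0 °C
Reagents that add atoms: carbon tetrabromide BrC(Br)(Br)Br
Why: Appel reaction, in which bromide displaces the alkoxyphosphonium ion by SN2 to give the primary allylic bromide with no allylic shift and no change of alkene geometry.

Step 3
Reactants: 3 (2E,6E)-8-bromo-3,7-dimethylocta-2,6-dien-1-yl acetate; 4 3-methylfuran
Product: 6 (2E,6E)-3,7-dimethyl-8-(4-methylfuran-2-yl)octa-2,6-dien-1-ol, via furyllithium 5 (not isolated)
Conditions: 2,2,6,6-tetramethylpiperidine (3.4 equiv), n-BuLi (3.3 equiv), THF, 0 °C; 4 (3.5 equiv), −78 → 0 °C; then 3, −78 °C → rt; H2O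
Reagents that add atoms: none
Why: Deprotonation then SN2 alkylation, in which the bulky lithium amide removes the less hindered C5–H of 4 (as it does for 3-methylthiophene), furyllithium 5 displaces the primary allylic bromide without transposition, and two further equivalents of 5 strip the acetate so that the free alcohol is obtained directly.

Step 4
Reactants: 6 (2E,6E)-3,7-dimethyl-8-(4-methylfuran-2-yl)octa-2,6-dien-1-ol; 7 allenylboronic acid pinacol ester [4,4,5,5-tetramethyl-2-(propa-1,2-dien-1-yl)-1,3,2-dioxaborolane]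
Product: 10 (4S,5E,9E)-6,10-dimethyl-11-(4-methylfuran-2-yl)undeca-5,9-dien-1-yn-4-ol, via dienal 8 (not isolated), via pinacol borate 9 (not isolated)
Conditions: IBX (1.3 equiv), EtOAc, 75 °C; evaporate, toluene, 4 Å MS, (S)-TRIP (10 mol%), 7 (1.5 equiv), −20 → 0 °C; filter, aq. NaHCO3
Reagents that add atoms: none
Why: Proposed new method: a one-flask oxidative enantioselective propargylation of a primary allylic alcohol, in which insoluble IBX (pentavalent iodine; unlike MnO2 it has no basic surface that would bind the acid catalyst) oxidises 6 to dienal 8 without touching the furan or the trisubstituted alkenes, and (S)-TRIP then hydrogen-bonds to a boronate oxygen of 7 while its phosphoryl oxygen holds the formyl hydrogen, so that the allenyl group is delivered through a closed six-membered SE2' transition state to the Si face of the aldehyde and sets the 4S carbinol, the product staying masked as borate 9 and therefore safe from the remaining oxidant until work-up; the closest known reaction type is the chiral phosphoric acid catalysed allenylboration of isolated aldehydes, together with tandem oxidation–olefination of allylic alcohols.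

Step 5
Reactants: 11 2,6-dimethylbenzene-1,4-diol (2,6-dimethylhydroquinone)
Product: 12 2,6-dimethyl-1,4-phenylene diacetate
Conditions: Ac2O, pyridine, DMAP (cat.), CH2Cl2, rt
Reagents that add atoms: acetic anhydride CC(=O)OC(C)=O
Why: DMAP-catalysed O-acetylation protects the air-sensitive hydroquinone and makes the ring electron-poor enough for a clean side-chain bromination.

Step 6
Reactants: 12 2,6-dimethyl-1,4-phenylene diacetate
Product: 13 2-(bromomethyl)-6-methyl-1,4-phenylene diacetate
Conditions: NBS (1.0 equiv), AIBN (cat.), PhCF3, 80 °C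
Reagents that add atoms: N-bromosuccinimide O=C1CCC(=O)N1Br
Why: Wohl–Ziegler radical bromination, in which the two methyl groups are equivalent and the acetoxy groups suppress ring bromination, so one equivalent of NBS gives mainly the monobromide (as known for methylhydroquinone diacetate) and unreacted 12 is recycled.

Step 7
Reactants: 10 (4S,5E,9E)-6,10-dimethyl-11-(4-methylfuran-2-yl)undeca-5,9-dien-1-yn-4-ol; 13 2-(bromomethyl)-6-methyl-1,4-phenylene diacetate
Product: 16 2-[(2E,5S,6E,10E)-5-hydroxy-3,7,11-trimethyl-12-(4-methylfuran-2-yl)dodeca-2,6,10-trien-1-yl]-6-methylbenzene-1,4-diol, via alkenylalane 14 (not isolated), via coupled diacetate 15 (not isolated)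
Conditions: AlMe3 (3.5 equiv), Cp2ZrCl2 (0.2 equiv), H2O (1.5 equiv), CH2Cl2, −20 → 0 °C; evaporate, THF, 13 (1.2 equiv), Pd(PPh3)4 (5 mol%), 0 °C → rt; then MeOH, K2CO3, rt, argon; aq. NH4Cl/Na2S2O4
Reagents that add atoms: trimethylaluminium C[Al](C)C
Why: Negishi zirconium-catalysed carboalumination adds Me–Al syn across the terminal alkyne (methyl to the internal carbon) to give E-alkenylalane 14, zerovalent palladium then couples 14 with the benzylic bromide with retention of geometry (Negishi alkenylalane–benzyl halide coupling) so that the 2E alkene is fixed, and carbonate methanolysis of the two aryl acetates frees the hydroquinone, while the carbinol centre is not involved and is kept cold to prevent ionisation of its aluminium alkoxide.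

**Compound list**
1 | geranyl acetate, (2E)-3,7-dimethylocta-2,6-dien-1-yl acetate | CC(=O)OC/C=C(\C)CCC=C(C)C | starting material
2 | (2E,6E)-8-hydroxy-3,7-dimethylocta-2,6-dien-1-yl acetate | CC(=O)OC/C=C(\C)CC/C=C(\C)CO | intermediate
3 | (2E,6E)-8-bromo-3,7-dimethylocta-2,6-dien-1-yl acetate | CC(=O)OC/C=C(\C)CC/C=C(\C)CBr | intermediate
4 | 3-methylfuran | Cc1ccoc1 | starting material
5 | (4-methylfuran-2-yl)lithium | [Li]c1cc(C)co1 | intermediate (not isolated)
6 | (2E,6E)-3,7-dimethyl-8-(4-methylfuran-2-yl)octa-2,6-dien-1-ol | OC/C=C(\C)CC/C=C(\C)Cc1cc(C)co1 | intermediate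
7 | allenylboronic acid pinacol ester, 4,4,5,5-tetramethyl-2-(propa-1,2-dien-1-yl)-1,3,2-dioxaborolane | C=C=CB1OC(C)(C)C(C)(C)O1 | starting material
8 | (2E,6E)-3,7-dimethyl-8-(4-methylfuran-2-yl)octa-2,6-dienal | O=C/C=C(\C)CC/C=C(\C)Cc1cc(C)co1 | intermediate (not isolated)
9 | 2-{[(4S,5E,9E)-6,10-dimethyl-11-(4-methylfuran-2-yl)undeca-5,9-dien-1-yn-4-yl]oxy}-4,4,5,5-tetramethyl-1,3,2-dioxaborolane | C/C(=C\[C@@H](OB1OC(C)(C)C(C)(C)O1)CC#C)CC/C=C(\C)Cc1cc(C)co1 | intermediate (not isolated)
10 | (4S,5E,9E)-6,10-dimethyl-11-(4-methylfuran-2-yl)undeca-5,9-dien-1-yn-4-ol | C/C(=C\[C@@H](O)CC#C)CC/C=C(\C)Cc1cc(C)co1 | intermediate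
11 | 2,6-dimethylbenzene-1,4-diol | Cc1cc(O)cc(C)c1O | starting material
12 | 2,6-dimethyl-1,4-phenylene diacetate | CC(=O)Oc1cc(C)c(OC(C)=O)c(C)c1 | intermediate
13 | 2-(bromomethyl)-6-methyl-1,4-phenylene diacetate | CC(=O)Oc1cc(C)c(OC(C)=O)c(CBr)c1 | intermediate
14 | [(1E,4S,5E,9E)-4-(dimethylalumanyloxy)-2,6,10-trimethyl-11-(4-methylfuran-2-yl)undeca-1,5,9-trien-1-yl]dimethylalane | C/C(=C\[C@@H](O[Al](C)C)C/C(C)=C/[Al](C)C)CC/C=C(\C)Cc1cc(C)co1 | intermediate (not isolated)
15 | dimethylaluminium alkoxide of 2-[(2E,5S,6E,10E)-5-hydroxy-3,7,11-trimethyl-12-(4-methylfuran-2-yl)dodeca-2,6,10-trien-1-yl]-6-methyl-1,4-phenylene diacetate | C/C(=C\[C@@H](O[Al](C)C)C/C(C)=C/Cc1cc(OC(C)=O)cc(C)c1OC(C)=O)CC/C=C(\C)Cc1cc(C)co1 | intermediate (not isolated)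
16 | 2-[(2E,5S,6E,10E)-5-hydroxy-3,7,11-trimethyl-12-(4-methylfuran-2-yl)dodeca-2,6,10-trien-1-yl]-6-methylbenzene-1,4-diol (CNP0172089.1) | C/C(=C\[C@@H](O)C/C(C)=C/Cc1cc(O)cc(C)c1O)CC/C=C(\C)Cc1cc(C)co1 | target

**Step count**
Total steps: 7. Longest linear sequence: 5 steps (1, 2, 3, 4, 7).

**Three steps most likely to fail, with fallbacks**

Step 4 (the proposed new step). The spent and unspent iodine oxidant, or incomplete oxidation, may slow the allenylboration or lower the enantiomeric excess. The fallback uses known chemistry, sets out from 6 and returns at 10. Alcohol 6 is oxidised with MnO2 in CH2Cl2 at room temperature, and dienal 8 is filtered, isolated and purified. The purified aldehyde is then submitted to the established chiral phosphoric acid catalysed allenylboration with 7 ((S)-TRIP 20 mol%, 4 Å MS, toluene, 0 °C). This sequence forms no compound outside the list (F0).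

Step 3. Lithiation of 4 may give some of the C2 anion, which leads to a 2,3-disubstituted furan that is hard to remove, and SN2' attack or Wurtz coupling may lower the yield. The fallback sets out from 3 and returns at 6, and fixes the methyl position through a butenolide. Commercial 3-methylfuran-2(5H)-one is silylated (TIPSOTf, Et3N, CH2Cl2) to triisopropyl[(3-methylfuran-2-yl)oxy]silane F1. Alkylation of F1 with 3, promoted by AgOCOCF3 in CH2Cl2 at −40 °C, takes place at C5 of the silyloxyfuran and gives the butenolide (2E,6E)-3,7-dimethyl-8-(4-methyl-5-oxo-2,5-dihydrofuran-2-yl)octa-2,6-dien-1-yl acetate F2. Reduction with i-Bu2AlH (CH2Cl2, −78 °C) removes the acetate and gives the lactol (2E,6E)-8-(5-hydroxy-4-methyl-2,5-dihydrofuran-2-yl)-3,7-dimethylocta-2,6-dien-1-ol F3, which loses water on dilute acid work-up to give furan 6.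

Step 7. Lewis acidic AlMe3 may ionise the allylic aluminium alkoxide or attack the furan, Al–Me groups may attack the aryl acetates before coupling, and the free hydroquinone oxidises in air under base. The fallback sets out from 10 and 13 and returns at 16; it separates the three events and moves the coupling to boron. After the same carboalumination of 10, the alkenylalane is quenched with 2-isopropoxy-4,4,5,5-tetramethyl-1,3,2-dioxaborolane to give the isolable boronate (1E,4S,5E,9E)-2,6,10-trimethyl-11-(4-methylfuran-2-yl)-1-(4,4,5,5-tetramethyl-1,3,2-dioxaborolan-2-yl)undeca-1,5,9-trien-4-ol F4. Suzuki–Miyaura coupling of F4 with 13 (PdCl2(dppf), K3PO4, THF/H2O, 40 °C) gives 2-[(2E,5S,6E,10E)-5-hydroxy-3,7,11-trimethyl-12-(4-methylfuran-2-yl)dodeca-2,6,10-trien-1-yl]-6-methyl-1,4-phenylene diacetate F5. A separate methanolysis (K2CO3, MeOH, argon, Na2S2O4 work-up) then gives 16.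

**Further compounds**
F0 | step 4 | none | none
F1 | step 3 | triisopropyl[(3-methylfuran-2-yl)oxy]silane | Cc1ccoc1O[Si](C(C)C)(C(C)C)C(C)C
F2 | step 3 | (2E,6E)-3,7-dimethyl-8-(4-methyl-5-oxo-2,5-dihydrofuran-2-yl)octa-2,6-dien-1-yl acetate (racemic at the ring carbon) | CC(=O)OC/C=C(\C)CC/C=C(\C)CC1OC(=O)C(C)=C1
F3 | step 3 | (2E,6E)-8-(5-hydroxy-4-methyl-2,5-dihydrofuran-2-yl)-3,7-dimethylocta-2,6-dien-1-ol (mixture of ring diastereomers) | OC/C=C(\C)CC/C=C(\C)CC1OC(O)C(C)=C1
F4 | step 7 | (1E,4S,5E,9E)-2,6,10-trimethyl-11-(4-methylfuran-2-yl)-1-(4,4,5,5-tetramethyl-1,3,2-dioxaborolan-2-yl)undeca-1,5,9-trien-4-ol | C/C(=C\[C@@H](O)C/C(C)=C/B1OC(C)(C)C(C)(C)O1)CC/C=C(\C)Cc1cc(C)co1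
F5 | step 7 | 2-[(2E,5S,6E,10E)-5-hydroxy-3,7,11-trimethyl-12-(4-methylfuran-2-yl)dodeca-2,6,10-trien-1-yl]-6-methyl-1,4-phenylene diacetate | C/C(=C\[C@@H](O)C/C(C)=C/Cc1cc(OC(C)=O)cc(C)c1OC(C)=O)CC/C=C(\C)Cc1cc(C)co1
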